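The ring is read as a masked 2-silyloxycyclohexa-1,3-diene. In the 7-oxabicyclo[4.1.0]heptane numbering of the target, the ketone carbon C2 and the methyl-bearing oxirane carbon C1 are the two carbons of a silyl ynol ether; C3 (acyloxy carbon), C4, C5 and C6 (oxirane CH) come from an enantioenriched 3-substituted hexa-1,5-diene. One tandem enyne cross-metathesis/ring-closing metathesis joins C2 to C3 and C1 to C6, expels ethylene and delivers the cross-conjugated silyl dienol ether, which is then oxygenated at C3 and across C1–C6. The precursor is the acyclic (3R)-3-ethenyl-2-methylidenehex-5-enal plus triisopropylsilyloxypropyne.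

Key step: step 7

Remark: compounds 1, 2 and 8 are taken as commercial; the sense of induction in steps 1 and 11 is assigned by analogy with cyclohex-2-enone and 2-methylprop-2-en-1-ol and is not verified on these substrates.

Step 1
Reactants: 1 5,6-dihydro-2H-pyran-2-one; 2 potassium vinyltrifluoroborate
Product: 3 (4R)-4-ethenyltetrahydro-2H-pyran-2-one
Conditions: [Rh(cod)2]PF6 (3 mol%), (R)-BINAP, toluene/H2O, 100 °C
Reagents that add atoms: none
Why: Hayashi–Miyaura rhodium-catalysed asymmetric 1,4-addition of an alkenylboron reagent to an unsaturated lactone, in which the (R)-BINAP complex selects the face that gives the 4R centre (with cyclohex-2-enone, (S)-BINAP gives the S adduct).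

Step 2
Reactants: 3 (4R)-4-ethenyltetrahydro-2H-pyran-2-one
Product: 4 (4R)-4-ethenyltetrahydro-2H-pyran-2-ol (lactol as anomer mixture)
Conditions: i-Bu2AlH, CH2Cl2, −78 °C; Rochelle salt work-up
Reagents that add atoms: none
Why: Partial reduction of a δ-lactone to the lactol at low temperature is standard and the stereocentre is remote from the reacting carbonyl.

Step 3
Reactants: 4 (4R)-4-ethenyltetrahydro-2H-pyran-2-ol
Product: 5 (3S)-3-ethenylhex-5-en-1-ol
Conditions: Ph3PCH3Br, KOt-Bu, THF, 0 °C to rt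
Reagents that add atoms: methyltriphenylphosphonium bromide, [Br-].C[P+](c1ccccc1)(c1ccccc1)c1ccccc1
Why: Wittig methylenation of the open hydroxy-aldehyde form of the lactol installs the second terminal alkene and frees the primary alcohol without touching the stereocentre (the descriptor changes by priority only).

Step 4
Reactants: 5 (3S)-3-ethenylhex-5-en-1-ol
Product: 6 (3S)-3-ethenylhex-5-enal
Conditions: Dess–Martin periodinane, NaHCO3, CH2Cl2, 0 °C to rt
Reagents that add atoms: none
Why: Dess–Martin oxidation of a primary alcohol, with the stereocentre β to the new aldehyde and therefore not epimerisable by enolisation.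

Step 5
Reactants: 6 (3S)-3-ethenylhex-5-enal
Product: 7 (3R)-3-ethenyl-2-methylidenehex-5-enal
Conditions: aq. CH2O (37%), pyrrolidine (10 mol%), propionic acid (10 mol%), i-PrOH, 45 °C
Reagents that add atoms: formaldehyde, C=O
Why: Amine-catalysed Mannich condensation/elimination (organocatalytic α-methylenation of an aldehyde) converts the CH2 next to the aldehyde into the 1,1-disubstituted enal under buffered conditions that should leave the now allylic stereocentre intact.

Step 6
Reactants: 8 1-propynyllithium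
Product: 10 triisopropyl(prop-1-yn-1-yloxy)silane, via lithium prop-1-yn-1-olate 9 (not isolated)
Conditions: t-BuOOH, LiN(SiMe3)2, THF, −78 °C; add 8, −78 to 0 °C; then i-Pr3SiOTf, −78 °C
Reagents that add atoms: tert-butyl hydroperoxide, CC(C)(C)OO; triisopropylsilyl trifluoromethanesulfonate, CC(C)[Si](C(C)C)(C(C)C)OS(=O)(=O)C(F)(F)F
Why: Oxidation of a lithium acetylide by lithium tert-butylperoxide gives the ynolate, which the bulky silyl triflate captures on oxygen (established route to silyl ynol ethers).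

Step 7
Reactants: 7 (3R)-3-ethenyl-2-methylidenehex-5-enal; 10 triisopropyl(prop-1-yn-1-yloxy)silane
Product: 11 2-[(1R)-4-methyl-3-[tri(propan-2-yl)silyloxy]cyclohexa-2,4-dien-1-yl]prop-2-enal
Conditions: RuCl2(=CHPh)(H2IMes)(PCy3) (second-generation Grubbs catalyst, 10 mol%), 10 (1.5 equiv, slow addition), benzene (0.02 M), 60 °C, Ar purge
Reagents that add atoms: none
Why: Proposed new method: the ruthenium alkylidene formed at the unhindered allyl terminus of 7 should add to the polarised ynol ether with its carbene carbon on the methyl-bearing alkyne carbon (the orientation alkylidenes show with enol ethers), giving a silyloxy-stabilised vinylcarbene that closes the ring by metathesis onto the vinyl group and expels ethylene. The closest known reactions are the tandem enyne cross-metathesis/ring-closing metathesis of simple alkynes with hexa-1,5-diene to cyclohexa-1,3-dienes and the ring-closing enyne metathesis of siloxyalkynes; the intermolecular use of a siloxyalkyne is the untested element. The six-membered ring closes by ring-closing metathesis in the endo sense, with both former alkyne carbons inside the ring. No new stereocentre is formed and the existing allylic centre is not touched. The step needs regiocontrol (silyloxy carbon bonded to the CH next to the stereocentre), which the steric difference between the two terminal alkenes and the electronic bias of the ynol ether should secure, while slow alkyne addition and ethylene removal suppress the methylidene-initiated path to the regioisomer. The 1,1-disubstituted enal alkene is expected to be inert to the catalyst.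

Step 8
Reactants: 11 2-[(1R)-4-methyl-3-[tri(propan-2-yl)silyloxy]cyclohexa-2,4-dien-1-yl]prop-2-enal
Product: 13 2-[(1S,6S)-6-hydroxy-4-methyl-5-oxocyclohex-3-en-1-yl]prop-2-enal, via siloxy oxirane 12 (not isolated)
Conditions: dimethyldioxirane (1.05 equiv, acetone), CH2Cl2, −78 to −40 °C; then HF·pyridine, THF, −40 to 0 °C
Reagents that add atoms: dimethyldioxirane, CC1(C)OO1
Why: Rubottom oxidation, in which the electron-rich silyl enol ether double bond is epoxidised on the face anti to the adjacent side chain and fluoride-assisted collapse of the siloxy oxirane gives the α'-hydroxy enone with the new carbinol centre trans to the side chain.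

Step 9
Reactants: 13 2-[(1S,6S)-6-hydroxy-4-methyl-5-oxocyclohex-3-en-1-yl]prop-2-enal
Product: 14 (1S,6S)-3-methyl-2-oxo-6-(3-oxoprop-1-en-2-yl)cyclohex-3-en-1-yl 3-methylbutanoate
Conditions: 3-methylbutanoyl chloride, pyridine, DMAP (cat.), CH2Cl2, 0 °C
Reagents that add atoms: 3-methylbutanoyl chloride, CC(C)CC(Cl)=O
Why: DMAP-catalysed acylation of the secondary hydroxyl of the α-hydroxy ketone, the only hydroxyl present.

Step 10
Reactants: 14 (1S,6S)-3-methyl-2-oxo-6-(3-oxoprop-1-en-2-yl)cyclohex-3-en-1-yl 3-methylbutanoate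
Product: 15 (1S,2S,6S)-2-hydroxy-6-(3-hydroxyprop-1-en-2-yl)-3-methylcyclohex-3-en-1-yl 3-methylbutanoate
Conditions: NaBH4, CeCl3·7H2O, MeOH, −78 °C
Reagents that add atoms: none
Why: Luche reduction effects 1,2-reduction of both the ring enone and the enal, and axial hydride delivery to the half-chair with both ring substituents equatorial (as in carvone to cis-carveol) should place the new ring hydroxyl trans to the ester and cis to the side chain.

Step 11
Reactants: 15 (1S,2S,6S)-2-hydroxy-6-(3-hydroxyprop-1-en-2-yl)-3-methylcyclohex-3-en-1-yl 3-methylbutanoate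
Product: 16 (1S,2S,6R)-2-hydroxy-6-[(2S)-2-(hydroxymethyl)oxiran-2-yl]-3-methylcyclohex-3-en-1-yl 3-methylbutanoate
Conditions: Ti(Oi-Pr)4 (10 mol%), L-(+)-diethyl tartrate (12 mol%), t-BuOOH, 4 Å MS, CH2Cl2, −20 °C
Reagents that add atoms: tert-butyl hydroperoxide, CC(C)(C)OO
Why: Sharpless asymmetric epoxidation of the primary 2-substituted allylic alcohol under reagent control, where L-(+)-tartrate (which converts 2-methylprop-2-en-1-ol into (S)-2-methylglycidol) sets the quaternary oxirane carbon, and any slow epoxidation of the ring allylic alcohol is syn-directed and leads to the product of step 12.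

Step 12
Reactants: 16 (1S,2S,6R)-2-hydroxy-6-[(2S)-2-(hydroxymethyl)oxiran-2-yl]-3-methylcyclohex-3-en-1-yl 3-methylbutanoate
Product: 17 (1R,2R,3S,4R,6S)-2-hydroxy-4-[(2S)-2-(hydroxymethyl)oxiran-2-yl]-1-methyl-7-oxabicyclo[4.1.0]heptan-3-yl 3-methylbutanoate
Conditions: VO(acac)2 (5 mol%), t-BuOOH, CH2Cl2, 0 °C to rt
Reagents that add atoms: tert-butyl hydroperoxide, CC(C)(C)OO
Why: Hydroxyl-directed vanadium-catalysed epoxidation delivers oxygen to the trisubstituted ring alkene syn to the allylic hydroxyl, that is cis to the side chain and trans to the ester, the face that nucleophilic epoxidation of the enone would not reach.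

Step 13
Reactants: 17 (1R,2R,3S,4R,6S)-2-hydroxy-4-[(2S)-2-(hydroxymethyl)oxiran-2-yl]-1-methyl-7-oxabicyclo[4.1.0]heptan-3-yl 3-methylbutanoate
Product: 18 (1S,3S,4R,6S)-4-[(2R)-2-formyloxiran-2-yl]-1-methyl-2-oxo-7-oxabicyclo[4.1.0]heptan-3-yl 3-methylbutanoate
Conditions: Dess–Martin periodinane (3 equiv), NaHCO3, CH2Cl2, rt
Reagents that add atoms: none
Why: Double Dess–Martin oxidation restores the ring ketone and gives the non-enolisable epoxy aldehyde, and the only epimerisable centre (the acyloxy carbon) already has the more stable trans arrangement.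

Step 14
Reactants: 18 (1S,3S,4R,6S)-4-[(2R)-2-formyloxiran-2-yl]-1-methyl-2-oxo-7-oxabicyclo[4.1.0]heptan-3-yl 3-methylbutanoate
Product: 19 (1S,3S,4R,6S)-4-[(2R)-2-(1-hydroxybut-3-en-1-yl)oxiran-2-yl]-1-methyl-2-oxo-7-oxabicyclo[4.1.0]heptan-3-yl 3-methylbutanoate (carbinol epimers)
Conditions: allylboronic acid pinacol ester, CH2Cl2, rt; aqueous work-up
Reagents that add atoms: allylboronic acid pinacol ester, C=CCB1OC(C)(C)C(C)(C)O1
Why: Allylboration with a pinacol allylboronate is selective for the aldehyde over the ring ketone and the ester, and the new carbinol centre (formed as a mixture) is removed in step 16.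

Step 15
Reactants: 19 (1S,3S,4R,6S)-4-[(2R)-2-(1-hydroxybut-3-en-1-yl)oxiran-2-yl]-1-methyl-2-oxo-7-oxabicyclo[4.1.0]heptan-3-yl 3-methylbutanoate
Product: 20 (1S,3S,4R,6S)-4-[(2R)-2-(1-hydroxy-4-methylpent-3-en-1-yl)oxiran-2-yl]-1-methyl-2-oxo-7-oxabicyclo[4.1.0]heptan-3-yl 3-methylbutanoate (carbinol epimers)
Conditions: RuCl2(=CH-2-(i-PrO)C6H4)(H2IMes) (second-generation Hoveyda–Grubbs catalyst, 5 mol%), 2-methylbut-2-ene/CH2Cl2, 40 °C
Reagents that add atoms: 2-methylbut-2-ene, CC=C(C)C
Why: Olefin cross-metathesis of a terminal alkene with excess 2-methylbut-2-ene installs the prenyl terminus, and the catalyst tolerates epoxides, ketone, ester and free hydroxyl.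

Step 16
Reactants: 20 (1S,3S,4R,6S)-4-[(2R)-2-(1-hydroxy-4-methylpent-3-en-1-yl)oxiran-2-yl]-1-methyl-2-oxo-7-oxabicyclo[4.1.0]heptan-3-yl 3-methylbutanoate
Product: 21 (1S,3S,4R,6S)-1-methyl-4-[(2R)-2-(4-methylpent-3-enoyl)oxiran-2-yl]-2-oxo-7-oxabicyclo[4.1.0]heptan-3-yl 3-methylbutanoate
Conditions: Dess–Martin periodinane, NaHCO3, CH2Cl2, 0 °C
Reagents that add atoms: none
Why: Buffered Dess–Martin oxidation converts both carbinol epimers into the β,γ-unsaturated ketone without base-induced conjugation of the alkene.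

Step 17
Reactants: 21 (1S,3S,4R,6S)-1-methyl-4-[(2R)-2-(4-methylpent-3-enoyl)oxiran-2-yl]-2-oxo-7-oxabicyclo[4.1.0]heptan-3-yl 3-methylbutanoate
Product: 22 (1S,3S,4R,6S)-4-[(2R)-2-[(2E)-4-hydroperoxy-4-methylpent-2-enoyl]oxiran-2-yl]-1-methyl-2-oxo-7-oxabicyclo[4.1.0]heptan-3-yl 3-methylbutanoate (CNP0131119.1)
Conditions: O2, tetraphenylporphyrin (cat.), visible light, CH2Cl2, −20 °C
Reagents that add atoms: dioxygen, O=O
Why: Schenck ene reaction of singlet oxygen, in which abstraction of the activated hydrogen of the CH2 next to the ketone (on the more crowded side of the trisubstituted alkene) should give the tertiary allylic hydroperoxide with the double bond shifted into conjugation as the E isomer, while epoxides, ketones and ester are inert.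

Compound list
1 | 5,6-dihydro-2H-pyran-2-one | O=C1C=CCCO1 | starting material
2 | potassium vinyltrifluoroborate | C=C[B-](F)(F)F.[K+] | starting material
3 | (4R)-4-ethenyltetrahydro-2H-pyran-2-one | O=C1C[C@H](C=C)CCO1 | intermediate
4 | (4R)-4-ethenyltetrahydro-2H-pyran-2-ol (anomer mixture) | OC1C[C@H](C=C)CCO1 | intermediate
5 | (3S)-3-ethenylhex-5-en-1-ol | C=CC[C@H](C=C)CCO | intermediate
6 | (3S)-3-ethenylhex-5-enal | C=CC[C@H](C=C)CC=O | intermediate
7 | (3R)-3-ethenyl-2-methylidenehex-5-enal | C=CC[C@H](C=C)C(=C)C=O | intermediate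
8 | 1-propynyllithium | [Li]C#CC | starting material
9 | lithium prop-1-yn-1-olate | CC#C[O-].[Li+] | intermediate (not isolated)
10 | triisopropyl(prop-1-yn-1-yloxy)silane | CC#CO[Si](C(C)C)(C(C)C)C(C)C | intermediate
11 | 2-[(1R)-4-methyl-3-[tri(propan-2-yl)silyloxy]cyclohexa-2,4-dien-1-yl]prop-2-enal | O=CC(=C)[C@@H]1CC=C(C)C(O[Si](C(C)C)(C(C)C)C(C)C)=C1 | intermediate
12 | 2-[(1S,2S,6S)-5-methyl-6-[tri(propan-2-yl)silyloxy]-7-oxabicyclo[4.1.0]hept-4-en-2-yl]prop-2-enal (oxirane oxygen trans to the propenal group) | O=CC(=C)[C@@H]1CC=C(C)[C@@]2(O[Si](C(C)C)(C(C)C)C(C)C)O[C@@H]12 | intermediate (not isolated)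
13 | 2-[(1S,6S)-6-hydroxy-4-methyl-5-oxocyclohex-3-en-1-yl]prop-2-enal | O[C@@H]1C(=O)C(C)=CC[C@H]1C(=C)C=O | intermediate
14 | (1S,6S)-3-methyl-2-oxo-6-(3-oxoprop-1-en-2-yl)cyclohex-3-en-1-yl 3-methylbutanoate | CC(C)CC(=O)O[C@@H]1C(=O)C(C)=CC[C@H]1C(=C)C=O | intermediate
15 | (1S,2S,6S)-2-hydroxy-6-(3-hydroxyprop-1-en-2-yl)-3-methylcyclohex-3-en-1-yl 3-methylbutanoate | CC(C)CC(=O)O[C@@H]1[C@@H](O)C(C)=CC[C@H]1C(=C)CO | intermediate
16 | (1S,2S,6R)-2-hydroxy-6-[(2S)-2-(hydroxymethyl)oxiran-2-yl]-3-methylcyclohex-3-en-1-yl 3-methylbutanoate | CC(C)CC(=O)O[C@@H]1[C@@H](O)C(C)=CC[C@H]1[C@]1(CO)CO1 | intermediate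
17 | (1R,2R,3S,4R,6S)-2-hydroxy-4-[(2S)-2-(hydroxymethyl)oxiran-2-yl]-1-methyl-7-oxabicyclo[4.1.0]heptan-3-yl 3-methylbutanoate | CC(C)CC(=O)O[C@@H]1[C@@H](O)[C@@]2(C)O[C@H]2C[C@H]1[C@]1(CO)CO1 | intermediate
18 | (1S,3S,4R,6S)-4-[(2R)-2-formyloxiran-2-yl]-1-methyl-2-oxo-7-oxabicyclo[4.1.0]heptan-3-yl 3-methylbutanoate | CC(C)CC(=O)O[C@@H]1C(=O)[C@@]2(C)O[C@H]2C[C@H]1[C@]1(C=O)CO1 | intermediate
19 | (1S,3S,4R,6S)-4-[(2R)-2-(1-hydroxybut-3-en-1-yl)oxiran-2-yl]-1-methyl-2-oxo-7-oxabicyclo[4.1.0]heptan-3-yl 3-methylbutanoate (carbinol epimers) | CC(C)CC(=O)O[C@@H]1C(=O)[C@@]2(C)O[C@H]2C[C@H]1[C@]1(C(O)CC=C)CO1 | intermediate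
20 | (1S,3S,4R,6S)-4-[(2R)-2-(1-hydroxy-4-methylpent-3-en-1-yl)oxiran-2-yl]-1-methyl-2-oxo-7-oxabicyclo[4.1.0]heptan-3-yl 3-methylbutanoate (carbinol epimers) | CC(C)CC(=O)O[C@@H]1C(=O)[C@@]2(C)O[C@H]2C[C@H]1[C@]1(C(O)CC=C(C)C)CO1 | intermediate
21 | (1S,3S,4R,6S)-1-methyl-4-[(2R)-2-(4-methylpent-3-enoyl)oxiran-2-yl]-2-oxo-7-oxabicyclo[4.1.0]heptan-3-yl 3-methylbutanoate | CC(C)CC(=O)O[C@@H]1C(=O)[C@@]2(C)O[C@H]2C[C@H]1[C@]1(C(=O)CC=C(C)C)CO1 | intermediate
22 | (1S,3S,4R,6S)-4-[(2R)-2-[(2E)-4-hydroperoxy-4-methylpent-2-enoyl]oxiran-2-yl]-1-methyl-2-oxo-7-oxabicyclo[4.1.0]heptan-3-yl 3-methylbutanoate | CC(C)CC(=O)O[C@@H]1C(=O)[C@@]2(C)O[C@H]2C[C@H]1[C@]1(C(=O)/C=C/C(C)(C)OO)CO1 | target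

Total step count: 17. Longest linear sequence: 16 (steps 1–5 and 7–17; step 6 is a one-step branch).

Steps most likely to fail

Step 7 (Proposed new method). The catalyst may be arrested as the silyloxy-stabilised carbene, and methylidene-first addition to the alkyne would scramble the regiochemistry; the product, a reactive diene carrying an enal, may also dimerise by cycloaddition. The fallback uses known carbonyl chemistry and makes the same two ring bonds in two operations. It sets out from lactol 4 and comes back to the route at 13.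
- Acetalisation (MeOH, PPTS) should give (4R)-4-ethenyl-2-methoxytetrahydro-2H-pyran F1.
- Ozonolysis of its only alkene (O3, CH2Cl2/MeOH, −78 °C; Me2S) should give (4R)-2-methoxytetrahydro-2H-pyran-4-carbaldehyde F2.
- Addition of 2-lithio-2-ethyl-1,3-dithiane (THF, −78 °C) forms the bond between the future ketone carbon and the carbinol carbon and should give (2-ethyl-1,3-dithian-2-yl)[(4R)-2-methoxytetrahydro-2H-pyran-4-yl]methanol F3.
- Dithiane cleavage (I2, NaHCO3, aqueous acetone), acetal hydrolysis (aqueous HCl/THF) and intramolecular aldol condensation (piperidinium acetate) close the ring at the methyl-bearing carbon. With equilibration of the ketol centre to the trans isomer this should give (5S,6S)-6-hydroxy-5-(2-hydroxyethyl)-2-methylcyclohex-2-en-1-one F4.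
- Selective oxidation of the primary alcohol (TEMPO, PhI(OAc)2) should give 2-[(1S,6S)-6-hydroxy-4-methyl-5-oxocyclohex-3-en-1-yl]acetaldehyde F5.
- α-Methylenation under the conditions of step 5 then gives 13.

Step 17. Singlet oxygen may abstract hydrogen from a methyl group instead of the CH2 next to the ketone, giving the secondary hydroperoxide isomer, and the product hydroperoxide may decompose on handling. The fallback brings the peroxide in as a protected building block by cross-metathesis. It sets out from keto aldehyde 18 and comes back at the target 22.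
- Aldehyde-selective vinylation with CH2=CHTi(Oi-Pr)3 (from CH2=CHMgBr and ClTi(Oi-Pr)3, THF, −78 to −30 °C) should give (1S,3S,4R,6S)-4-[(2R)-2-(1-hydroxyprop-2-en-1-yl)oxiran-2-yl]-1-methyl-2-oxo-7-oxabicyclo[4.1.0]heptan-3-yl 3-methylbutanoate F6.
- Dess–Martin oxidation should give the vinyl ketone (1S,3S,4R,6S)-1-methyl-2-oxo-4-[(2R)-2-(prop-2-enoyl)oxiran-2-yl]-7-oxabicyclo[4.1.0]heptan-3-yl 3-methylbutanoate F7.
- The partner is made from 2-methylbut-3-en-2-ol by acid-catalysed perhydrolysis (50% H2O2, cat. H2SO4) to 2-hydroperoxy-2-methylbut-3-ene F8, then capping with 2-methoxypropene (PPTS) to 2-[(2-methoxypropan-2-yl)peroxy]-2-methylbut-3-ene F9.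
- Cross-metathesis of F7 with F9 (second-generation Hoveyda–Grubbs catalyst, CH2Cl2, 40 °C) should give the E enone peroxyketal (1S,3S,4R,6S)-4-[(2R)-2-[(2E)-4-[(2-methoxypropan-2-yl)peroxy]-4-methylpent-2-enoyl]oxiran-2-yl]-1-methyl-2-oxo-7-oxabicyclo[4.1.0]heptan-3-yl 3-methylbutanoate F10.
- Mild hydrolysis of the peroxyketal (AcOH/THF/H2O) releases 22.

Step 11. Mismatched double diastereoselection, binding of the catalyst by the ring hydroxyl and titanium-promoted acyl migration or transesterification of the neighbouring ester may erode the selectivity at the quaternary oxirane carbon. The fallback moves the side-chain epoxidation ahead of the reduction and changes it to iminium catalysis. It sets out from enal 14 and comes back at 16.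
- Asymmetric epoxidation of the α-substituted acrolein (aqueous H2O2, diarylprolinol silyl ether catalyst of the enantiomeric series that delivers the 2R oxirane, CH2Cl2, rt) should give (1S,6R)-6-[(2R)-2-formyloxiran-2-yl]-3-methyl-2-oxocyclohex-3-en-1-yl 3-methylbutanoate F11.
- Luche reduction of both carbonyl groups under the conditions of step 10 then gives 16 directly.

Further compounds
F1 | step 7 | (4R)-4-ethenyl-2-methoxytetrahydro-2H-pyran | COC1C[C@H](C=C)CCO1
F2 | step 7 | (4R)-2-methoxytetrahydro-2H-pyran-4-carbaldehyde | COC1C[C@H](C=O)CCO1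
F3 | step 7 | (2-ethyl-1,3-dithian-2-yl)[(4R)-2-methoxytetrahydro-2H-pyran-4-yl]methanol | COC1C[C@H](C(O)C2(CC)SCCCS2)CCO1
F4 | step 7 | (5S,6S)-6-hydroxy-5-(2-hydroxyethyl)-2-methylcyclohex-2-en-1-one | O[C@@H]1C(=O)C(C)=CC[C@H]1CCO
F5 | step 7 | 2-[(1S,6S)-6-hydroxy-4-methyl-5-oxocyclohex-3-en-1-yl]acetaldehyde | O[C@@H]1C(=O)C(C)=CC[C@H]1CC=O
F6 | step 17 | (1S,3S,4R,6S)-4-[(2R)-2-(1-hydroxyprop-2-en-1-yl)oxiran-2-yl]-1-methyl-2-oxo-7-oxabicyclo[4.1.0]heptan-3-yl 3-methylbutanoate | CC(C)CC(=O)O[C@@H]1C(=O)[C@@]2(C)O[C@H]2C[C@H]1[C@]1(C(O)C=C)CO1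
F7 | step 17 | (1S,3S,4R,6S)-1-methyl-2-oxo-4-[(2R)-2-(prop-2-enoyl)oxiran-2-yl]-7-oxabicyclo[4.1.0]heptan-3-yl 3-methylbutanoate | CC(C)CC(=O)O[C@@H]1C(=O)[C@@]2(C)O[C@H]2C[C@H]1[C@]1(C(=O)C=C)CO1
F8 | step 17 | 2-hydroperoxy-2-methylbut-3-ene | C=CC(C)(C)OO
F9 | step 17 | 2-[(2-methoxypropan-2-yl)peroxy]-2-methylbut-3-ene | C=CC(C)(C)OOC(C)(C)OC
F10 | step 17 | (1S,3S,4R,6S)-4-[(2R)-2-[(2E)-4-[(2-methoxypropan-2-yl)peroxy]-4-methylpent-2-enoyl]oxiran-2-yl]-1-methyl-2-oxo-7-oxabicyclo[4.1.0]heptan-3-yl 3-methylbutanoate | CC(C)CC(=O)O[C@@H]1C(=O)[C@@]2(C)O[C@H]2C[C@H]1[C@]1(C(=O)/C=C/C(C)(C)OOC(C)(C)OC)CO1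
F11 | step 11 | (1S,6R)-6-[(2R)-2-formyloxiran-2-yl]-3-methyl-2-oxocyclohex-3-en-1-yl 3-methylbutanoate | CC(C)CC(=O)O[C@@H]1C(=O)C(C)=CC[C@H]1[C@]1(C=O)CO1
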